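The runs were generated by integration with constants of no real substance, and the scatter is random.

At 2.5 d something had to be done to the south flask, and I decided to choose by comparing two reservoirs: the Q not yet turned over, and what had been made but no longer stood as X.

in all of them: Q 20 mM; E 20.4 mM
- south: J 0.20 mM; temperature 25 °C; the very flask that is asked about, followed so far
- south-east: J 0.40 mM; temperature 10 °C; run made earlier
- flask: J 0.200 mM; temperature 25 °C; time 2.5 d

| south: time / d | south: X / % | south-east: time / h | south-east: X / % |
|---|---|---|---|
| 0.208 | 26.1 | 4.00 | 7.4 |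
| 0.417 | 40.9 | 12.0 | 18.2 |
| 0.625 | 44.9 | 25.0 | 29.3 |
| 1.25 | 45.6 | 30.0 | 30.7 |
| 2.50 | 38.9 | 48.0 | 40.3 |

(standard deviation of a reading: 1 percentage point)

- cedar: at 2.5 d take out 90 % of the X then present, then wait 2.5 d
- maple: at 2.5 d raise the temperature by 25 K, then wait 2.5 d
- elm: at 2.5 d add E, 100 % of the amount charged, then wait 2.5 d
- birch: change nothing and wait 2.5 d more

- X taken out counts as made
- on the list of suspects stand: Q + E -> X; Q + J -> G; E -> L; X <-> D; 2 E -> Z
- additions bring no volume worth counting

- X, in percent of the Q first charged, at 2.5 d
- the option that brings most further X ("none" if no option brings more than 2 percentage points) (cedar / maple / elm / birch / none)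
- X present, with what was taken out counted in, in percent of the Q first charged, after cedar
- X present, with what was taken out counted in, in percent of the Q first charged, after birch

How fast was X made? I took the first south reading, 26.1 % at 0.208 d, as second order with nearly equal charges, which gave k·c_Q = 1.70 d⁻¹. On that clock the south flask had made 80.9 % by 2.5 d, leaving 19.1 % of the Q by my reckoning.

How much had moved on? X read 38.9 %, so by my reckoning 42 percentage points had left X, more than the Q left. That made 1.08 for the ratio I named h, the amount made but no longer X per amount of X.

Where did h stand against the equilibrium constant K of X ⇌ D? The X readings fell from 45.6 % to 38.9 % while by my reckoning more was being made, and I read that as h lying below K, with X sinking further under birch. Elm draws on the smaller reservoir. Cedar lifts h to 10.8, which pulls X back if K lies under that. I could read from the two runs no direction in which heat moves K, so I did not price maple; of the rest I backed cedar.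

The forecast gave 39.2 % now, 39 % after cedar and 32 % after birch, and chose elm: “elm wins clearly”.

The flask gives 38.0 %. The best option is maple, with 24 points, against 8.8 points for cedar, −2.2 points for elm and −11 points for birch. X comes to 46.8 % after cedar and 27.4 % after birch.

    Q + E → X (k = 0.00128 M⁻¹ s⁻¹, Ea = 76.0 kJ mol⁻¹)
    Q + J → G (k = 0.237 M⁻¹ s⁻¹, Ea = 59.0 kJ mol⁻¹)
    E → L (k = 1.24 × 10⁻⁸ s⁻¹, Ea = 127 kJ mol⁻¹)
    X ⇌ D (K = 2.61, k = 5.15 × 10⁻⁶ s⁻¹, Ea = 91.0 kJ mol⁻¹, ΔH = −66.0 kJ mol⁻¹)
    2 E → Z (k = 2.03 × 10⁻⁴ M⁻¹ s⁻¹, Ea = 72.0 kJ mol⁻¹)
    (constants at 25 °C)

K is 2.61, above the h of 1.08 and below cedar's 10.8; under birch X fell by 11 points, and with cedar the count of X rose by 8.8 points. Maple acts on the same reservoir: X ⇌ D is the largest single effect on its gain, which drops from 24 points to 7 points with that step struck out. The step gives off heat, so heating lowers K.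

In the neighbour with 82 mM of E, I reckoned Q as pseudo-first-order at the charged c_E, and my clock makes >99.9 %; with h carried over, my reckoning puts X near 48.1 %. The computed flask holds X at 44.8 % and D at 53.9 %.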